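Compare the two parts of the eta run: up to 0.500 d each day takes 0.600 /d of the Z still there, but between 1.25 d and 3.00 d it takes more, 1.03 /d. Call this later figure the fade: the share of the remaining Z that becomes E per day, read while Z falls from 43.4% to 7.10% of the charge. It is an apparent first-order constant, and it carries the scatter of the readings.

common to all: L 0.01 mol%; Q 9.5 µM
- eta: Z 0.10 M; run made earlier
- epsilon: Z 0.067 M; run made earlier
- beta: Z 0.15 M; run made earlier
- Monday's: Z 0.10 M; a single well-mixed tank run continuously and read at steady state, 3.0 d in it on average
- Wednesday's: Z 0.10 M; a closed flask charged with all of it at once and left for 3.0 d; time 3.0 d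
- Sunday's: Z 0.10 M (fed, over 2.40 d); a stirred flask in which Z is dosed at a steady rate over 2.40 d without added volume, worked up at 3.0 d; time 3.0 d

- eta (time / d: E / %): 0.250: 12.8; 0.500: 25.9; 1.25: 56.6; 3.00: 92.9
- epsilon (time / d: E / %): 0.833: 33.9; 1.67: 59.6; 2.50: 77.8; 4.00: 92.9
- beta (time / d: E / %): 0.250: 15.3; 0.625: 36.1; 1.67: 81.2; 4.00: 99.0

(readings scatter by 0.5 percentage points)

- the stated concentrations are those of everything mixed, before any reaction; amounts are the same in each set-up
- the feed brings no volume worth counting
- the earlier runs were made in a closed, stirred flask

* the set-up with the highest amount of E at the outlet or at the end, in percent of the Z put in ("none" if the first two lie within 2 percentage points) (Monday's / Wednesday's / Sunday's / none)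
* amount of E at the outlet or at the end, in percent of the Z put in, Monday's
* amount of E at the outlet or at the end, in percent of the Z put in, Wednesday's
* amount of E at the outlet or at the end, in percent of the Z put in, Sunday's

Here are my books for one charge, counting each part as either Z or E. Wednesday's repeats the eta run, so its last reading stands: 92.9% as E and 7.10% as Z. Monday's tank holds its contents 3.0 d on average, so at steady state the fade sends 75.6% out as E and 24.4% out as Z, a level inside the range where you read the fade. Sunday's flask receives 0.417 /d of the charge, and by the fade I reckon 36.9% as Z when the feed stops. By the same reckoning, the last 0.600 d cut that to 19.8%, so E closes the book at 80.2%. I would therefore choose Wednesday's, ahead of Sunday's by 13 percentage points.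

The forecast also names Wednesday's, with 73.5% for Monday's, 92.8% for Wednesday's and 75% for Sunday's, on this ground: “Integrated Michaelis–Menten fits all three runs”. We part most on Sunday's, where my figure is higher.

The flask gives Wednesday's: 75.3% for Monday's, 93.6% for Wednesday's and 77.1% for Sunday's.

    Z + L ⇌ J (K = 25.0 /M, k = 54.0 /M/s)
    J → L + E (k = 0.106 /s)
    L + Q ⇌ G, settled at all times (K = 81200 /M)
    2 Z → X (k = 1.31 × 10⁻⁸ /M/s)

The fade put Monday's 0.30 points above the flask and Sunday's 3.1 points above it. Now take the neighbouring flask, Wednesday's read at 20 h. Start from the 6.4% of Z that Wednesday's holds at 3.00 d and run the fade backwards over the 2.17 d between them. You expect 59.6% as Z, above the range where you read the fade, and so 40.4% as E. That reading holds 40.7% as E and 59.3% as Z.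

The readings were generated by integration with constants of no real substance.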